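I had no rate constants for the south flask, so I began from what its readings could give in their place: a count of turnovers, and a time constant for how fast that count was closing.

the same everywhere: left-handed substrate 20 mM; right-handed substrate 20 mM
- south: reagent 12 mM; catalyst 3 mM; the very flask that is asked about, followed so far
- south-west: reagent 12 mM; catalyst 2 mM; run made earlier
- flask: reagent 12.0 mM; catalyst 3.0 mM; time 2.0 h

- south (time / min: left-handed product / %, left-handed substrate / %): 8.00: 4.4, 44.8; 12.0: 4.9, 42.3; 20.0: 6.7, 38.3; 25.0: 8.2, 36.1; 40.0: 9.0, 31.7; 60.0: 11.2, 28.5; 90.0: 13.4, 24.4
- south-west (time / min: left-handed product / %, left-handed substrate / %): 1.33: 0.4, 48.3; 2.00: 0.6, 49.3; 3.00: 1.6, 47.9; 5.00: 1.3, 48.1; 8.00: 2.5, 45.6; 12.0: 3.9, 44.6; 20.0: 5.3, 40.7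

(standard deviation of a reading: 0.5 percentage points)

- Monday's: at 2.0 h add reagent, 100 % of the amount charged, then wait 4.0 h
- Sunday's: change nothing and wait 4.0 h more
- Tuesday's: at 2.0 h take out 90 % of the left-handed product then present, then wait 4.0 h
- Saturday's: at 2.0 h add catalyst, 50.0 % of the amount charged, then wait 4.0 h

- catalyst is single-handed; left-handed substrate and right-handed substrate are mirror images of each other, charged as a racemate, each of them at the stated concentration
- removed left-handed product is counted in
- additions bring no volume worth counting

- left-handed product, in percent of the left-handed substrate and right-handed substrate together first charged, at 2.0 h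
- the remedy with the largest gain of left-handed product, or "none" below 2 percentage points (Monday's / Sunday's / Tuesday's / Saturday's / none)
- left-handed product present, with what was taken out counted in, in percent of the left-handed substrate and right-handed substrate together first charged, after Tuesday's
- left-handed product present, with what was taken out counted in, in percent of the left-handed substrate and right-handed substrate together first charged, after Saturday's

I assumed that each left-handed substrate lost costs one reagent, and I carried the turnover budget, 4.00 here, meaning [reagent] charged over [catalyst] charged. One turnover in this flask moves 7.50 % of the substrates charged, and the left-handed substrate holds 6.67 turnovers, more than the budget, so reagent is the limiting reagent.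

I then turned the question round and asked what waiting or more catalyst would need in order to clear the margin. In the south run at 90.0 min, left-handed product read 0.523 of the left-handed substrate lost, so a gain of 2 percentage points needs 0.509 turnovers still open at 2.0 h. Reagent left in the south run, reckoned from the scattered readings of the loss, fell from 8.5 points to 4.4 points between 60.0 min and 90.0 min, which reads as a time constant of 45.6 min, and carried forward as a plain decay this gave my estimate of 2.3 points at 2.0 h. That is 0.304 open turnovers, fewer than needed.

My reckoning therefore gave 14.5 % now and, counting the open turnovers as used, 15.7 % after Saturday's, whose catalyst adds no reagent. Monday's reckoned to a gain of about 12 points, with left-handed substrate then the limit, since by my estimate the reagent after the addition exceeded the left-handed substrate remaining. The count concerns reagent used, so I put no number on Tuesday's.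

The forecast gave 14.3 %, a little under mine, with Monday's best, 15.6 % after Tuesday's and 15.7 % after Saturday's, on the ground that "Adding reagent lets most of the remaining substrate react". The flask gave 13.4 %; Monday's led with a gain of 12 points, Tuesday's reached 21.0 % and Saturday's 15.0 %.

    reagent + catalyst + right-handed substrate → catalyst + right-handed product (k = 9.50 M⁻² min⁻¹)
    left-handed product ⇌ right-handed product (k = 0.160 min⁻¹)
    reagent + catalyst + left-handed substrate → catalyst + left-handed product (k = 480 M⁻² min⁻¹)

In this flask reagent stood at 11 % of its charge at 120 min, which is 0.435 open turnovers, fewer than the 0.509 required, and Sunday's gained 1.5 points. The neighbour charged with 0.75 mM of catalyst had a budget of 16.0, and with 48 % of its reagent left at 120 min it had used 8.32 turnovers, each worth 1.88 % of the substrates charged. At the share read in the south run that reckons to 8.11 % of left-handed product, and that neighbour held 7.86 %.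

The readings stem from a simulated flask for an exercise.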